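**Retrosynthetic overview**
- The ten-membered carbocycle is closed last, by ring-closing metathesis at C4=C5 (Z); only a desilylation follows.
- Before that, C8 is inverted and acylated in one Mitsunobu step with angelic acid.
- Key late coupling: zinc Barbier union (C7–C8) of a C6-chiral 3-(bromomethyl)butenolide (C5–C7, C11–C13) with a keto aldehyde (C8–C10, C1–C4, C14, C15) that carries the C10 carbinol.
- The keto aldehyde comes from (R)-2-methylglycidol, 1,3-dithiane and a homoallyl Grignard reagent.
- The butenolide (first ring formed) comes from propargyl alcohol and acrolein via Sharpless kinetic resolution, trans-hydroalumination/iodination and carboxylative lactonisation.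

Assumption: atom labels C1–C15 follow the usual germacranolide numbering (lactone C6/C7/C11/C12, ester at C8, carbinol C10, ketone C1).

**Keto aldehyde branch**

Step 1
Reactants: 1 1,3-dithiane; 2 (R)-2-methylglycidol
Product: 4 (2S)-3-(1,3-dithian-2-yl)-2-methylpropane-1,2-diol, via 2-lithio-1,3-dithiane 3 (not isolated)
Conditions: 1 (2.3 equiv), n-BuLi (2.2 equiv), THF, −30 °C; then 2, −30 → 0 °C; H2O
Reagents that add atoms: none
Why: Corey–Seebach umpolung, the dithiane anion opens the epoxide by SN2 at its unhindered CH2, so the quaternary centre C10 is carried over unchanged from the glycidol (the Payne rearrangement of its alkoxide is degenerate and leads to the same enantiomer).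

Step 2
Reactants: 4 (2S)-3-(1,3-dithian-2-yl)-2-methylpropane-1,2-diol
Product: 5 2-[(2S)-2-methyl-2,3-bis(triethylsilyloxy)propyl]-1,3-dithiane
Conditions: Et3SiOTf (2.4 equiv), 2,6-lutidine, CH2Cl2, −78 → 0 °C
Reagents that add atoms: triethylsilyl triflate, CC[Si](CC)(CC)OS(=O)(=O)C(F)(F)F
Why: Silylation with a silyl triflate is strong enough to cap the tertiary as well as the primary hydroxyl.

Step 3
Reactants: 5 2-[(2S)-2-methyl-2,3-bis(triethylsilyloxy)propyl]-1,3-dithiane
Product: 6 (2S)-3-(1,3-dithian-2-yl)-2-methyl-2-(triethylsilyloxy)propanal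
Conditions: (COCl)2, DMSO, CH2Cl2, −78 → −30 °C; then Et3N, −78 °C → rt
Reagents that add atoms: none
Why: Swern oxidation applied directly to the bis-silyl ether, the chlorosulfonium salt cleaves only the primary Et3Si ether and oxidises it to the aldehyde while the tertiary ether and the dithiane are inert.

Step 4
Reactants: 6 (2S)-3-(1,3-dithian-2-yl)-2-methyl-2-(triethylsilyloxy)propanal; 7 4-bromo-2-methylbut-1-ene
Product: 9 (2S,3RS)-1-(1,3-dithian-2-yl)-2,6-dimethyl-2-(triethylsilyloxy)hept-6-en-3-ol, via Grignard reagent 8 (not isolated)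
Conditions: 7, Mg turnings, THF, rt → 40 °C; then 6, THF, −78 → 0 °C; H2O
Reagents that add atoms: none
Why: Grignard addition to a non-enolisable aldehyde forms the C1–C2 bond; the new carbinol is an epimer mixture, which is irrelevant because it is oxidised in the next step.

Step 5
Reactants: 9 (2S,3RS)-1-(1,3-dithian-2-yl)-2,6-dimethyl-2-(triethylsilyloxy)hept-6-en-3-ol
Product: 10 (2S)-1-(1,3-dithian-2-yl)-2,6-dimethyl-2-(triethylsilyloxy)hept-6-en-3-one
Conditions: (COCl)2, DMSO, CH2Cl2, −78 °C; Et3N, → 0 °C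
Reagents that add atoms: none
Why: Swern oxidation gives the C1 ketone and is compatible with the dithiane, the silyl ether and the alkene.

Step 6
Reactants: 10 (2S)-1-(1,3-dithian-2-yl)-2,6-dimethyl-2-(triethylsilyloxy)hept-6-en-3-one
Product: 11 (3S)-3,7-dimethyl-4-oxo-3-(triethylsilyloxy)oct-7-enal
Conditions: MeI (excess), CaCO3, MeCN/H2O (9:1), 45 °C
Reagents that add atoms: water, O
Why: S-Methylation and hydrolysis unmask the dithiane (Corey–Seebach) under CaCO3-buffered conditions that spare the silyl ether, the ketone and the 1,1-disubstituted alkene.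

**Butenolide branch**

Step 7
Reactants: 12 prop-2-yn-1-ol
Product: 13 tert-butyldimethyl(prop-2-yn-1-yloxy)silane
Conditions: t-BuMe2SiCl, imidazole, CH2Cl2, 0 °C → rt
Reagents that add atoms: tert-butyldimethylsilyl chloride, CC(C)(C)[Si](C)(C)Cl
Why: Standard silyl protection of the primary hydroxyl, which later becomes C13.

Step 8
Reactants: 13 tert-butyldimethyl(prop-2-yn-1-yloxy)silane; 14 acrolein
Product: 16 rac-6-(tert-butyldimethylsilyloxy)hex-1-en-4-yn-3-ol, via lithium acetylide 15 (not isolated)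
Conditions: n-BuLi, THF, −78 °C; then 14, −78 °C; H2O
Reagents that add atoms: none
Why: Acetylide 1,2-addition to acrolein at low temperature gives the racemic vinyl alkynyl carbinol (C6).

Step 9
Reactants: 16 rac-6-(tert-butyldimethylsilyloxy)hex-1-en-4-yn-3-ol
Product: 17 (3R)-6-(tert-butyldimethylsilyloxy)hex-1-en-4-yn-3-ol
Conditions: Ti(OiPr)4 (10 mol %), D-(−)-diisopropyl tartrate (15 mol %), t-BuOOH (0.6 equiv), 4 Å molecular sieves, CH2Cl2, −20 °C, to about 55 % conversion
Reagents that add atoms: none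
Why: Sharpless kinetic resolution, with the D-(−)-tartrate the S enantiomer is epoxidised at its vinyl group much faster, so unreacted (R)-17 is recovered in high ee and fixes C6.

Step 10
Reactants: 17 (3R)-6-(tert-butyldimethylsilyloxy)hex-1-en-4-yn-3-ol
Product: 19 (3R,4Z)-6-(tert-butyldimethylsilyloxy)-5-iodohexa-1,4-dien-3-ol, via cyclic vinylalanate 18 (not isolated)
Conditions: NaAlH2(OCH2CH2OMe)2 (Red-Al), THF, 0 °C → rt; then iodine (I2), THF, −78 °C
Reagents that add atoms: iodine, II
Why: Hydroxyl-directed trans-hydroalumination puts hydride on the proximal and aluminium on the distal alkyne carbon (five-membered alanate), and iodinolysis with retention gives the Z iodoalkene with iodine cis to the carbinol carbon.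

Step 11
Reactants: 19 (3R,4Z)-6-(tert-butyldimethylsilyloxy)-5-iodohexa-1,4-dien-3-ol
Product: 22 (5R)-3-[(tert-butyldimethylsilyloxy)methyl]-5-vinylfuran-2(5H)-one, via dilithio species 20 (not isolated), via Z-hydroxy acid 21 (not isolated)
Conditions: t-BuLi (3.1 equiv), Et2O, −78 °C; CO2 (gas), −78 → 0 °C; then 1 M HCl, rt
Reagents that add atoms: carbon dioxide, O=C=O
Why: Iodine–lithium exchange with retention of alkene geometry, carboxylation and acid-induced lactonisation of the cis γ-hydroxy acid give the butenolide without touching C6.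

Step 12
Reactants: 22 (5R)-3-[(tert-butyldimethylsilyloxy)methyl]-5-vinylfuran-2(5H)-one
Product: 23 (5R)-3-(bromomethyl)-5-vinylfuran-2(5H)-one
Conditions: Ph3PBr2, CH2Cl2, 0 °C → rt
Reagents that add atoms: triphenylphosphine dibromide, BrP(Br)(c1ccccc1)(c1ccccc1)c1ccccc1
Why: Ph3PBr2 converts the primary allylic silyl ether directly into the bromide (Appel-type, via an alkoxyphosphonium salt) without base, so the acidic C6–H is not epimerised.

**Coupling and endgame**

Step 13
Reactants: 11 (3S)-3,7-dimethyl-4-oxo-3-(triethylsilyloxy)oct-7-enal; 23 (5R)-3-(bromomethyl)-5-vinylfuran-2(5H)-one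
Product: 25 (4R,5R)-4-[(1S,3S)-1-hydroxy-3,7-dimethyl-4-oxo-3-(triethylsilyloxy)oct-7-en-1-yl]-3-methylene-5-vinyldihydrofuran-2(3H)-one, via allylzinc bromide 24 (not isolated)
Conditions: Zn dust, THF/sat. aq NH4Cl (2:1), 0 °C → rt
Reagents that add atoms: none
Why: Barbier allylation, the allylzinc reacts at its γ-carbon (C7) anti to the C6 vinyl group through a Zimmerman–Traxler chair with the aldehyde chain equatorial, which gives the trans-disubstituted α-methylene lactone and the S carbinol at C8 (the C8 epimer of the target), and the aldehyde reacts in preference to the hindered ketone.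

Step 14
Reactants: 25 (4R,5R)-4-[(1S,3S)-1-hydroxy-3,7-dimethyl-4-oxo-3-(triethylsilyloxy)oct-7-en-1-yl]-3-methylene-5-vinyldihydrofuran-2(3H)-one; 26 angelic acid [(Z)-2-methylbut-2-enoic acid]
Product: 27 (1R,3S)-3,7-dimethyl-1-[(2R,3R)-4-methylene-5-oxo-2-vinyltetrahydrofuran-3-yl]-4-oxo-3-(triethylsilyloxy)oct-7-en-1-yl (2Z)-2-methylbut-2-enoate
Conditions: 26 (2 equiv), PPh3, DIAD, toluene, 0 °C → rt
Reagents that add atoms: none
Why: Mitsunobu esterification, SN2 displacement of the oxyphosphonium group by angelate inverts C8 to the required R configuration, and because the acid is never activated as an acylating agent the Z enoate does not isomerise to the tiglate.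

Step 15
Reactants: 27 (1R,3S)-3,7-dimethyl-1-[(2R,3R)-4-methylene-5-oxo-2-vinyltetrahydrofuran-3-yl]-4-oxo-3-(triethylsilyloxy)oct-7-en-1-yl (2Z)-2-methylbut-2-enoate
Product: 28 (3aR,4R,6S,10Z,11aR)-6,10-dimethyl-3-methylene-2,7-dioxo-6-(triethylsilyloxy)-2,3,3a,4,5,6,7,8,9,11a-decahydrocyclodeca[b]furan-4-yl (2Z)-2-methylbut-2-enoate
Conditions: second-generation Grubbs catalyst (H2IMes)(PCy3)Cl2Ru=CHPh (15 mol %), toluene (1 mM), 100 °C
Reagents that add atoms: none
Why: Ring-closing metathesis between the vinyl group and the 1,1-disubstituted alkene expels ethene, and a trisubstituted olefin in a ten-membered ring trans-fused to the lactone is expected to form as the Z (cis-cyclodecene) isomer; the angelate and the α-methylene lactone are poor metathesis partners.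

Step 16
Reactants: 28 (3aR,4R,6S,10Z,11aR)-6,10-dimethyl-3-methylene-2,7-dioxo-6-(triethylsilyloxy)-2,3,3a,4,5,6,7,8,9,11a-decahydrocyclodeca[b]furan-4-yl (2Z)-2-methylbut-2-enoate
Product: 29 (3aR,4R,6S,10Z,11aR)-6-hydroxy-6,10-dimethyl-3-methylene-2,7-dioxo-2,3,3a,4,5,6,7,8,9,11a-decahydrocyclodeca[b]furan-4-yl (2Z)-2-methylbut-2-enoate
Conditions: HF·pyridine, THF/pyridine, 0 °C → rt
Reagents that add atoms: none
Why: Fluoride-mediated desilylation frees the tertiary C10 hydroxyl under buffered conditions that leave the α-methylene lactone, the angelate and the α-ketol intact.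

**Compound list**

1 | 1,3-dithiane | C1CSCSC1 | starting material
2 | (R)-2-methylglycidol [(2R)-(2-methyloxiran-2-yl)methanol] | OC[C@@]1(C)OC1 | starting material
3 | 2-lithio-1,3-dithiane | [Li]C1SCCCS1 | intermediate
4 | (2S)-3-(1,3-dithian-2-yl)-2-methylpropane-1,2-diol | OC[C@@](C)(O)CC1SCCCS1 | intermediate
5 | 2-[(2S)-2-methyl-2,3-bis(triethylsilyloxy)propyl]-1,3-dithiane | CC[Si](CC)(CC)OC[C@@](C)(O[Si](CC)(CC)CC)CC1SCCCS1 | intermediate
6 | (2S)-3-(1,3-dithian-2-yl)-2-methyl-2-(triethylsilyloxy)propanal | O=C[C@@](C)(O[Si](CC)(CC)CC)CC1SCCCS1 | intermediate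
7 | 4-bromo-2-methylbut-1-ene | C=C(C)CCBr | starting material
8 | (3-methylbut-3-en-1-yl)magnesium bromide | C=C(C)CC[Mg]Br | intermediate
9 | (2S,3RS)-1-(1,3-dithian-2-yl)-2,6-dimethyl-2-(triethylsilyloxy)hept-6-en-3-ol (both C3 epimers) | C=C(C)CCC(O)[C@@](C)(O[Si](CC)(CC)CC)CC1SCCCS1 | intermediate
10 | (2S)-1-(1,3-dithian-2-yl)-2,6-dimethyl-2-(triethylsilyloxy)hept-6-en-3-one | C=C(C)CCC(=O)[C@@](C)(O[Si](CC)(CC)CC)CC1SCCCS1 | intermediate
11 | (3S)-3,7-dimethyl-4-oxo-3-(triethylsilyloxy)oct-7-enal | C=C(C)CCC(=O)[C@@](C)(O[Si](CC)(CC)CC)CC=O | intermediate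
12 | prop-2-yn-1-ol | C#CCO | starting material
13 | tert-butyldimethyl(prop-2-yn-1-yloxy)silane | C#CCO[Si](C)(C)C(C)(C)C | intermediate
14 | acrolein (prop-2-enal) | C=CC=O | starting material
15 | lithium acetylide of 13 | [Li]C#CCO[Si](C)(C)C(C)(C)C | intermediate
16 | rac-6-(tert-butyldimethylsilyloxy)hex-1-en-4-yn-3-ol | C=CC(O)C#CCO[Si](C)(C)C(C)(C)C | intermediate
17 | (3R)-6-(tert-butyldimethylsilyloxy)hex-1-en-4-yn-3-ol | C=C[C@@H](O)C#CCO[Si](C)(C)C(C)(C)C | intermediate
18 | sodium cyclic vinylalanate (five-membered O–Al–C=C ring, two 2-methoxyethoxy groups on Al) | [Na+].C=C[C@H]1O[Al-](OCCOC)(OCCOC)C(CO[Si](C)(C)C(C)(C)C)=C1 | intermediate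
19 | (3R,4Z)-6-(tert-butyldimethylsilyloxy)-5-iodohexa-1,4-dien-3-ol | C=C[C@@H](O)/C=C(\I)CO[Si](C)(C)C(C)(C)C | intermediate
20 | dilithio species (lithium alkoxide and vinyllithium, Li cis to the carbinol carbon) | C=C[C@@H](O[Li])/C=C(\[Li])CO[Si](C)(C)C(C)(C)C | intermediate
21 | (2Z,4R)-2-[(tert-butyldimethylsilyloxy)methyl]-4-hydroxyhexa-2,5-dienoic acid | C=C[C@@H](O)/C=C(\C(=O)O)CO[Si](C)(C)C(C)(C)C | intermediate
22 | (5R)-3-[(tert-butyldimethylsilyloxy)methyl]-5-vinylfuran-2(5H)-one | C=C[C@H]1OC(=O)C(CO[Si](C)(C)C(C)(C)C)=C1 | intermediate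
23 | (5R)-3-(bromomethyl)-5-vinylfuran-2(5H)-one | C=C[C@H]1OC(=O)C(CBr)=C1 | intermediate
24 | allylzinc bromide from 23 | Br[Zn]CC1=C[C@@H](C=C)OC1=O | intermediate
25 | (4R,5R)-4-[(1S,3S)-1-hydroxy-3,7-dimethyl-4-oxo-3-(triethylsilyloxy)oct-7-en-1-yl]-3-methylene-5-vinyldihydrofuran-2(3H)-one | C=C1C(=O)O[C@H](C=C)[C@H]1[C@@H](O)C[C@](C)(O[Si](CC)(CC)CC)C(=O)CCC(C)=C | intermediate
26 | angelic acid [(Z)-2-methylbut-2-enoic acid] | C/C=C(/C)C(=O)O | starting material
27 | (1R,3S)-3,7-dimethyl-1-[(2R,3R)-4-methylene-5-oxo-2-vinyltetrahydrofuran-3-yl]-4-oxo-3-(triethylsilyloxy)oct-7-en-1-yl (2Z)-2-methylbut-2-enoate | C=C1C(=O)O[C@H](C=C)[C@H]1[C@H](OC(=O)/C(C)=C\C)C[C@](C)(O[Si](CC)(CC)CC)C(=O)CCC(C)=C | intermediate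
28 | (3aR,4R,6S,10Z,11aR)-6,10-dimethyl-3-methylene-2,7-dioxo-6-(triethylsilyloxy)-2,3,3a,4,5,6,7,8,9,11a-decahydrocyclodeca[b]furan-4-yl (2Z)-2-methylbut-2-enoate | C=C1C(=O)O[C@@H]2/C=C(/C)CCC(=O)[C@@](C)(O[Si](CC)(CC)CC)C[C@@H](OC(=O)/C(C)=C\C)[C@@H]12 | intermediate
29 | (3aR,4R,6S,10Z,11aR)-6-hydroxy-6,10-dimethyl-3-methylene-2,7-dioxo-2,3,3a,4,5,6,7,8,9,11a-decahydrocyclodeca[b]furan-4-yl (2Z)-2-methylbut-2-enoate (CNP0345906.2) | C=C1C(=O)O[C@@H]2/C=C(/C)CCC(=O)[C@@](C)(O)C[C@@H](OC(=O)/C(C)=C\C)[C@@H]12 | target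

**Step count**

Total steps: 16 (steps 1–6 keto aldehyde, steps 7–12 bromobutenolide, steps 13–16 coupling and endgame).
Longest linear sequence: 10 steps (1–6 then 13–16; the other branch, 7–12 then 13–16, is also 10).

**Steps most likely to fail, with fallbacks**

Step 15 (ring-closing metathesis to a trisubstituted Z olefin in a ten-membered ring). Slow initiation at the hindered olefins, oligomerisation or E/Z mixtures are the dangers. The fallback sets out from 25 and changes the order of events. The free carbinol 25 is cyclised first (same ruthenium catalyst, toluene, 1 mM, 100 °C) to the macrocyclic 8-epi alcohol F1. In that substrate no second enoate ester is present during metathesis, and a small hydroxyl replaces the bulky acyloxy group on the carbon next to the lactone. Mitsunobu esterification of F1 with 26 (PPh3, DIAD, toluene) then inverts C8 on the ring and returns to the route at 28.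

Step 14 (Mitsunobu inversion at the hindered C8 carbinol). Elimination towards C7 or C9, or no reaction, are the dangers. The fallback sets out from 25 and activates the alcohol as a sulfonate rather than an oxyphosphonium salt. ClCH2SO2Cl and pyridine in CH2Cl2 at 0 °C give the chloromethanesulfonate F2. SN2 displacement with caesium angelate (from 26 and Cs2CO3, with 18-crown-6, toluene, 60 °C) inverts C8 and comes back to the route at 27.

Step 11 (halogen–lithium exchange and carboxylation next to an allylic silyl ether). β-Elimination of the vinyllithium to an allene, or incomplete carboxylation, are the dangers. The fallback sets out from 19 and reaches 22 directly by palladium-catalysed carbonylative lactonisation (PdCl2(PPh3)2 cat., CO 1 atm, iPr2NEt, THF, rt). Oxidative addition to the vinyl iodide, CO insertion and capture of the acylpalladium by the cis hydroxyl close the butenolide. No organolithium is involved and no new compound is formed (F0). The reaction should be stopped at full conversion so that zerovalent palladium does not ionise the allylic lactone and erode the ee at C6.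

**Further compounds**

F1 | step 15 | (3aR,4S,6S,10Z,11aR)-4-hydroxy-6,10-dimethyl-3-methylene-6-(triethylsilyloxy)-3a,4,5,6,8,9-hexahydrocyclodeca[b]furan-2,7(3H,11aH)-dione | C=C1C(=O)O[C@@H]2/C=C(/C)CCC(=O)[C@@](C)(O[Si](CC)(CC)CC)C[C@H](O)[C@@H]12
F2 | step 14 | (1S,3S)-3,7-dimethyl-1-[(2R,3S)-4-methylene-5-oxo-2-vinyltetrahydrofuran-3-yl]-4-oxo-3-(triethylsilyloxy)oct-7-en-1-yl chloromethanesulfonate | C=C1C(=O)O[C@H](C=C)[C@H]1[C@@H](OS(=O)(=O)CCl)C[C@](C)(O[Si](CC)(CC)CC)C(=O)CCC(C)=C
F0 | step 11 | none | none
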